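**Strategy.** Lychnophorolide B is dissected at C1–C10, the bond joining the furanone ketone to its tetrasubstituted ether carbon. In the furanone ring (O, C3, C2, C1, C10) the ketone C1 stands 1,4 to the tiglate carbon C8 through C10 and C9, which is the pattern of a Stetter product. An aldehyde (C1), tied through the future ring oxygen to a β-alkoxy crotonate (C10=C9–C8), is cyclised by a chiral triazolylidene: one catalytic step closes the five-membered ring and sets C10. The precursor is an open-chain enol ether aldehyde. An indium Barbier coupling with a bromomethyl butenolide then adds the lactone, and ring-closing metathesis at C4=C5 closes the ten-membered ring.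

Key step: step 6

Numbering: C1–C15 are the germacrane numbers of the target (C1 ring ketone, C2=C3 enol ether, C4=C5, C6 lactone carbinol, C7, C8 tiglate carbon, C9 methylene, C10 quaternary ether carbon, C11–C13 methylene lactone, C14 methyl, C15 hydroxymethyl).

Remark: the sense of induction in step 3 (chelated titanium enolate model) is assigned from the usual transition-state model; if it proves opposite, the antipodal auxiliary, which is commercial, is used. In step 6 the catalyst enantiomer matched with the C3 substituent is identified in a first screen; both enantiomers are commercial.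

Step 1
Reactants: 1 2-methylidenepropane-1,3-diol
Product: 2 2-{[(tert-butyldimethylsilyl)oxy]methyl}prop-2-en-1-ol
Conditions: TBSCl (0.3 equiv), imidazole, THF, 0 °C (diol in excess)
Reagents that add atoms: tert-butyldimethylsilyl chloride, CC(C)(C)[Si](C)(C)Cl
Why: Silyl ether formation on a symmetric diol used in excess should give mainly the mono-ether (statistical monoprotection).

Step 2
Reactants: 2 mono-silyl ether
Product: 3 2-{[(tert-butyldimethylsilyl)oxy]methyl}prop-2-enal
Conditions: MnO2 (activated), CH2Cl2, 23 °C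
Reagents that add atoms: none
Why: MnO2 allylic oxidation should stop cleanly at the enal, which is used at once.

Step 3
Reactants: 4 1-[(4S)-4-benzyl-2-sulfanylidene-1,3-thiazolidin-3-yl]ethan-1-one; 3 enal
Product: 6 (3R)-1-[(4S)-4-benzyl-2-sulfanylidene-1,3-thiazolidin-3-yl]-4-{[(tert-butyldimethylsilyl)oxy]methyl}-3-hydroxypent-4-en-1-one, via chlorotitanium enolate 5 (not isolated)
Conditions: TiCl4, iPr2NEt, CH2Cl2, −78 °C; then 3, −78 °C
Reagents that add atoms: none
Why: Auxiliary-controlled acetate aldol addition of an N-acetyl thiazolidinethione: in the chelated chair transition state the benzyl group blocks one enolate face, which should set C3 as (R).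

Step 4
Reactants: 6 aldol adduct; 7 methyl but-2-ynoate
Product: 8 methyl (2E)-3-{[(3R)-1-[(4S)-4-benzyl-2-sulfanylidene-1,3-thiazolidin-3-yl]-4-{[(tert-butyldimethylsilyl)oxy]methyl}-1-oxopent-4-en-3-yl]oxy}but-2-enoate
Conditions: PMe3 (20 mol%), CH2Cl2, 0 → 23 °C
Reagents that add atoms: none
Why: Phosphine-catalysed oxa-Michael addition of the alcohol to the ynoate should give the (E)-β-alkoxy crotonate under conditions too weakly basic for retro-aldol or β-elimination.

Step 5
Reactants: 8 imide
Product: 9 methyl (2E)-3-{[(3R)-4-{[(tert-butyldimethylsilyl)oxy]methyl}-1-oxopent-4-en-3-yl]oxy}but-2-enoate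
Conditions: DIBAL-H (1.1 equiv), CH2Cl2, −78 °C; Rochelle salt
Reagents that add atoms: none
Why: Reductive cleavage of the N-acyl thiazolidinethione by DIBAL-H stops at the aldehyde and should be far faster than attack on the donor-substituted (vinylogous carbonate) ester.

Step 6
Reactants: 9 aldehyde
Product: 10 methyl 2-[(2R,5R)-5-(3-{[tert-butyldimethylsilyl]oxy}prop-1-en-2-yl)-2-methyl-3-oxooxolan-2-yl]acetate
Conditions: cis-2-(pentafluorophenyl)-5a,10b-dihydro-4H,6H-indeno[2,1-b][1,2,4]triazolo[4,3-d][1,4]oxazin-2-ium tetrafluoroborate (20 mol%, the enantiomer that delivers (2R,5R)-10 being chosen by trial), KN(SiMe3)2 (20 mol%), toluene, 23 °C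
Reagents that add atoms: none
Why: The free triazolylidene adds to the aldehyde and, after proton transfer, the Breslow intermediate (an acyl anion equivalent at C1) adds to the β-carbon C10 of the (E)-alkoxy crotonate; proton transfer and loss of the carbene release the ketone. This is the intramolecular Stetter reaction, the closest precedent being aldehydes tethered through oxygen to β-oxy crotonates, which close 2,2-disubstituted furan-3-ones. The oxolan-3-one ring closes in the 5-exo-trig mode (C1 attacks C10, C9 stays outside the ring). The new stereocentre C10 is set by the aminoindanol backbone of the catalyst, which blocks one face of the Breslow intermediate, reinforced by the C3 substituent, which stays pseudo-equatorial and ends cis to the CH2CO2Me group. The step needs conjugate addition to win over benzoin dimerisation and over β-elimination of the enol-ether oxygen from the enolisable aldehyde; the five-atom tether, the fixed (E) geometry of the acceptor and the pre-formed carbene without excess base should secure this.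

Step 7
Reactants: 10 keto ester
Product: 11 (2R,5R)-5-(3-{[tert-butyldimethylsilyl]oxy}prop-1-en-2-yl)-2-(2-hydroxyethyl)-2-methyloxolan-3-ol (both C3 epimers of the oxolane)
Conditions: LiAlH4, THF, 0 °C
Reagents that add atoms: none
Why: Hydride reduction takes ester and ketone to the diol, and the configuration of the new ring carbinol is irrelevant because it is re-oxidised.

Step 8
Reactants: 11 diol
Product: 12 2-[(2R,5R)-5-(3-{[tert-butyldimethylsilyl]oxy}prop-1-en-2-yl)-2-methyl-3-oxooxolan-2-yl]acetaldehyde
Conditions: (COCl)2, DMSO, CH2Cl2, −78 °C; Et3N, −78 → 0 °C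
Reagents that add atoms: none
Why: Swern oxidation activates both hydroxyls before base is added, so the 1,4-diol should give the keto aldehyde without lactol or lactone formation.

Step 9
Reactants: 13 racemic (4E)-hexa-1,4-dien-3-ol
Product: 14 (3S,4E)-hexa-1,4-dien-3-ol
Conditions: Ti(OiPr)4 (0.2 equiv), D-(−)-diisopropyl tartrate (0.24 equiv), tBuOOH (0.6 equiv), 4 Å molecular sieves, CH2Cl2, −20 °C
Reagents that add atoms: none
Why: Sharpless kinetic resolution: with the D-tartrate the (R)-enantiomer is epoxidised at its propenyl group much faster, so unreacted (S)-alcohol should be recovered enantioenriched.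

Step 10
Reactants: 14 (S)-dienol; 15 2-(bromomethyl)prop-2-enoic acid
Product: 16 (3S,4E)-hexa-1,4-dien-3-yl 2-(bromomethyl)prop-2-enoate
Conditions: DCC, DMAP (5 mol%), CH2Cl2, 0 °C
Reagents that add atoms: none
Why: Steglich esterification acylates the carbinol oxygen without touching the stereocentre.

Step 11
Reactants: 16 ester
Product: 17 (5R)-3-(bromomethyl)-5-[(1E)-prop-1-en-1-yl]furan-2(5H)-one
Conditions: second-generation Grubbs catalyst (5 mol%), CH2Cl2 (0.01 M), 40 °C
Reagents that add atoms: none
Why: Ring-closing metathesis: the catalyst should load on the terminal vinyl group and close onto the acrylate alkene to give the butenolide, leaving the slower propenyl group and the stereocentre untouched (a 5-vinyl regioisomer would be a different, separable compound).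

Step 12
Reactants: 12 keto aldehyde; 17 bromomethyl butenolide
Product: 19 (4R,5R)-4-[(1S)-1-hydroxy-2-{(2R,5R)-5-(3-{[tert-butyldimethylsilyl]oxy}prop-1-en-2-yl)-2-methyl-3-oxooxolan-2-yl}ethyl]-3-methylidene-5-[(1E)-prop-1-en-1-yl]oxolan-2-one, via allylindium dibromide 18 (not isolated)
Conditions: indium powder, THF/H2O (1:1), 23 °C
Reagents that add atoms: none
Why: Indium Barbier allylation: the allylindium reacts at its γ-carbon C7 on the face anti to the propenyl group at C6 (trans lactone), and its ring-fixed (E)-type geometry in a chair Zimmerman–Traxler transition state should give the anti (7R,8S) adduct, the aldehyde reacting in preference to the hindered ketone.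

Step 13
Reactants: 19 carbinol; 20 (2E)-2-methylbut-2-enoyl chloride (tigloyl chloride)
Product: 21 (1S)-1-[(3R,4R)-4-methylidene-5-oxo-2-[(1E)-prop-1-en-1-yl]oxolan-3-yl]-2-[(2R,5R)-5-(3-{[tert-butyldimethylsilyl]oxy}prop-1-en-2-yl)-2-methyl-3-oxooxolan-2-yl]ethyl (2E)-2-methylbut-2-enoate
Conditions: pyridine, DMAP (10 mol%), CH2Cl2, 0 → 23 °C
Reagents that add atoms: none
Why: DMAP-catalysed acylation esterifies the C8 hydroxyl with retention, and acylation of the open hydroxy ketone drains any ring-chain hemiketal.

Step 14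
Reactants: 21 tiglate
Product: 22 (1S)-1-[(3R,4R)-4-methylidene-5-oxo-2-[(1E)-prop-1-en-1-yl]oxolan-3-yl]-2-[(2R)-5-(3-{[tert-butyldimethylsilyl]oxy}prop-1-en-2-yl)-2-methyl-3-oxo-2,3-dihydrofuran-2-yl]ethyl (2E)-2-methylbut-2-enoate
Conditions: IBX (3 equiv), DMSO/toluene (1:2), 70 °C
Reagents that add atoms: none
Why: IBX dehydrogenation of a ketone to its enone: only C2 can enolise (C10 is quaternary) and the C3–H is allylic and α to oxygen, so the furan-3(2H)-one should form regioselectively.

Step 15
Reactants: 22 furanone diene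
Product: 23 15-O-(tert-butyldimethylsilyl)lychnophorolide B
Conditions: second-generation Hoveyda–Grubbs catalyst (20 mol%), 1,4-benzoquinone (20 mol%), toluene (1 mM), 80 °C, argon purge
Reagents that add atoms: none
Why: Ring-closing metathesis with loss of propene forms C4=C5 and so the ten-membered carbocycle; the bridged ring can hold only the (Z) ring-cis alkene, and metathesis with the α-methylene group would need a four-membered ring.

Step 16
Reactants: 23 silyl ether
Product: 24 lychnophorolide B
Conditions: HF·pyridine, pyridine/THF, 0 °C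
Reagents that add atoms: none
Why: Fluoride-mediated desilylation of the primary allylic silyl ether in a buffered medium should spare the tiglate, the methylene lactone and the furanone.

**Compound list**

1 | 2-methylidenepropane-1,3-diol | C=C(CO)CO | starting material
2 | 2-{[(tert-butyldimethylsilyl)oxy]methyl}prop-2-en-1-ol | C=C(CO)CO[Si](C)(C)C(C)(C)C | intermediate
3 | 2-{[(tert-butyldimethylsilyl)oxy]methyl}prop-2-enal | C=C(C=O)CO[Si](C)(C)C(C)(C)C | intermediate
4 | 1-[(4S)-4-benzyl-2-sulfanylidene-1,3-thiazolidin-3-yl]ethan-1-one | CC(=O)N1C(=S)SC[C@@H]1Cc1ccccc1 | starting material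
5 | trichlorotitanium enolate of 4 | C=C(O[Ti](Cl)(Cl)Cl)N1C(=S)SC[C@@H]1Cc1ccccc1 | intermediate (not isolated)
6 | (3R)-1-[(4S)-4-benzyl-2-sulfanylidene-1,3-thiazolidin-3-yl]-4-{[(tert-butyldimethylsilyl)oxy]methyl}-3-hydroxypent-4-en-1-one | C=C(CO[Si](C)(C)C(C)(C)C)[C@H](O)CC(=O)N1C(=S)SC[C@@H]1Cc1ccccc1 | intermediate
7 | methyl but-2-ynoate | CC#CC(=O)OC | starting material
8 | methyl (2E)-3-{[(3R)-1-[(4S)-4-benzyl-2-sulfanylidene-1,3-thiazolidin-3-yl]-4-{[(tert-butyldimethylsilyl)oxy]methyl}-1-oxopent-4-en-3-yl]oxy}but-2-enoate | COC(=O)/C=C(\C)O[C@H](CC(=O)N1C(=S)SC[C@@H]1Cc1ccccc1)C(=C)CO[Si](C)(C)C(C)(C)C | intermediate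
9 | methyl (2E)-3-{[(3R)-4-{[(tert-butyldimethylsilyl)oxy]methyl}-1-oxopent-4-en-3-yl]oxy}but-2-enoate | COC(=O)/C=C(\C)O[C@H](CC=O)C(=C)CO[Si](C)(C)C(C)(C)C | intermediate
10 | methyl 2-[(2R,5R)-5-(3-{[tert-butyldimethylsilyl]oxy}prop-1-en-2-yl)-2-methyl-3-oxooxolan-2-yl]acetate | COC(=O)C[C@@]1(C)O[C@H](CC1=O)C(=C)CO[Si](C)(C)C(C)(C)C | intermediate
11 | (2R,5R)-5-(3-{[tert-butyldimethylsilyl]oxy}prop-1-en-2-yl)-2-(2-hydroxyethyl)-2-methyloxolan-3-ol, both C3 epimers | OCC[C@@]1(C)O[C@H](CC1O)C(=C)CO[Si](C)(C)C(C)(C)C | intermediate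
12 | 2-[(2R,5R)-5-(3-{[tert-butyldimethylsilyl]oxy}prop-1-en-2-yl)-2-methyl-3-oxooxolan-2-yl]acetaldehyde | O=CC[C@@]1(C)O[C@H](CC1=O)C(=C)CO[Si](C)(C)C(C)(C)C | intermediate
13 | racemic (4E)-hexa-1,4-dien-3-ol | C/C=C/C(O)C=C | starting material
14 | (3S,4E)-hexa-1,4-dien-3-ol | C/C=C/[C@@H](O)C=C | intermediate
15 | 2-(bromomethyl)prop-2-enoic acid | C=C(CBr)C(=O)O | starting material
16 | (3S,4E)-hexa-1,4-dien-3-yl 2-(bromomethyl)prop-2-enoate | C/C=C/[C@@H](OC(=O)C(=C)CBr)C=C | intermediate
17 | (5R)-3-(bromomethyl)-5-[(1E)-prop-1-en-1-yl]furan-2(5H)-one | C/C=C/[C@H]1OC(=O)C(CBr)=C1 | intermediate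
18 | allylindium dibromide derived from 17 | C/C=C/[C@H]1OC(=O)C(C[In](Br)Br)=C1 | intermediate (not isolated)
19 | (4R,5R)-4-[(1S)-1-hydroxy-2-{(2R,5R)-5-(3-{[tert-butyldimethylsilyl]oxy}prop-1-en-2-yl)-2-methyl-3-oxooxolan-2-yl}ethyl]-3-methylidene-5-[(1E)-prop-1-en-1-yl]oxolan-2-one | C=C1C(=O)O[C@H](/C=C/C)[C@H]1[C@@H](O)C[C@@]2(C)O[C@H](CC2=O)C(=C)CO[Si](C)(C)C(C)(C)C | intermediate
20 | (2E)-2-methylbut-2-enoyl chloride (tigloyl chloride) | C/C=C(\C)C(=O)Cl | starting material
21 | C8 tiglate of 19 (oxolan-3-one stage) | C=C1C(=O)O[C@H](/C=C/C)[C@H]1[C@@H](OC(=O)/C(C)=C/C)C[C@@]2(C)O[C@H](CC2=O)C(=C)CO[Si](C)(C)C(C)(C)C | intermediate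
22 | furan-3(2H)-one obtained from 21 by C2=C3 dehydrogenation | C=C1C(=O)O[C@H](/C=C/C)[C@H]1[C@@H](OC(=O)/C(C)=C/C)C[C@@]2(C)OC(C(=C)CO[Si](C)(C)C(C)(C)C)=CC2=O | intermediate
23 | 15-O-(tert-butyldimethylsilyl)lychnophorolide B | C=C1C(=O)O[C@@H]2/C=C(/CO[Si](C)(C)C(C)(C)C)C3=CC(=O)[C@@](C)(C[C@H](OC(=O)/C(C)=C/C)[C@@H]12)O3 | intermediate
24 | lychnophorolide B (6R,7R,8S,10R) | C=C1C(=O)O[C@@H]2/C=C(/CO)C3=CC(=O)[C@@](C)(C[C@H](OC(=O)/C(C)=C/C)[C@@H]12)O3 | target

**Step count.** Total: 16 steps. Longest linear sequence: 13 steps (steps 1–8 and 12–16); steps 9–11 form the butenolide branch.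

**Steps most likely to fail**

Step 6. The aldehyde may enolise and expel the enol-ether oxygen by β-elimination, or the donor-substituted, trisubstituted acceptor may react too slowly and with poor facial control at C10. The fallback sets out from 8: displacement of the auxiliary with sodium phenylselenide (PhSeSePh, NaBH4, THF/EtOH, 0 °C) should give the selenoester Se-phenyl (3R)-4-{[(tert-butyldimethylsilyl)oxy]methyl}-3-{[(2E)-4-methoxy-4-oxobut-2-en-2-yl]oxy}pent-4-eneselenoate F1. Generation of the acyl radical ((Me3Si)3SiH, Et3B, air, benzene, 23 °C) and its 5-exo cyclisation onto the alkoxy crotonate under neutral conditions, with the C3 substituent pseudo-equatorial in a chair-like transition state, should give the 2,5-cis ketone and return to the route at 10.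

Step 15. The conjugated 1,1-disubstituted alkene next to the planar furanone may resist ring closure, so that oligomerisation through the propenyl group takes over. The fallback sets out from 21 and runs the metathesis before the dehydrogenation, on the oxolan-3-one, whose isolated 1,1-disubstituted alkene, sp3 C3 and cis-2,5 substituents are better disposed for closure. This should give the (3R)-2,3-dihydro macrocycle F2; IBX dehydrogenation as in step 14 then returns to the route at 23.

Step 12. Simple diastereoselection at C8 may be poor or reversed (syn instead of anti addition) if the reaction leaves the closed chair transition state in water. The fallback sets out from 12: the coupling is worked up for the syn adduct, the (1R)-carbinol epimer of 19 F3, and its hydroxyl is esterified with tiglic acid under Mitsunobu conditions (PPh3, DIAD, THF, 0 °C) with inversion at C8, returning to the route at 21.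

**Further compounds**

F1 | step 6 | Se-phenyl (3R)-4-{[(tert-butyldimethylsilyl)oxy]methyl}-3-{[(2E)-4-methoxy-4-oxobut-2-en-2-yl]oxy}pent-4-eneselenoate | COC(=O)/C=C(\C)O[C@H](CC(=O)[Se]c1ccccc1)C(=C)CO[Si](C)(C)C(C)(C)C
F2 | step 15 | (3R)-2,3-dihydro derivative of 23 (oxolan-3-one macrocycle) | C=C1C(=O)O[C@@H]2/C=C(/CO[Si](C)(C)C(C)(C)C)[C@H]3CC(=O)[C@@](C)(C[C@H](OC(=O)/C(C)=C/C)[C@@H]12)O3
F3 | step 12 | C8 epimer of 19, (1R)-carbinol | C=C1C(=O)O[C@H](/C=C/C)[C@H]1[C@H](O)C[C@@]2(C)O[C@H](CC2=O)C(=C)CO[Si](C)(C)C(C)(C)C
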